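# Proposal: synthesis of CNP0105745.1 (31) through a palladium-catalysed vinyl epoxide etherification that closes the oxepane at C6

## The problem

Compound 31 is an oxidised tetraprenyl (C20) chain folded into a 6,8-dioxabicyclo[3.2.2]nonan-7-one. Locants follow the order of the atoms in the line notation of 31: C1 (methyl on C2), C2=C3, C4, C5, C6, O7, C8, C9, C10, C11 (methyl C12)=C13, C14–O15, C16 (methyl C17), C18, C19, C20 (O21), O22, C23 (=O24), C25–O26. The oxepane (C6, O7, C8, C16, C18, C19, C20) is bridged between C6 and C16 by the ester unit C23(=O)–O22, which also closes a six-membered dioxanone (C6, O7, C8, C16, O22, C23); C6 and C8 each carry a (Z)-hydroxymethylpentenyl arm. Four stereocentres must be set: the fully substituted ether carbons C6 (R) and C16 (R) and the oxygenated methines C8 (S) and C20 (S). C8/C16 and C20/C6 are vicinal pairs that can each be fixed in one operation, but C18–C19 insulates the pairs from each other, so each needs its own absolute control, and the lactone can only close if C23 and O22 are cis across the ring. Fragile elements are the two Z-trisubstituted allylic alcohols (which must stay masked while C23 is oxidised), the α-alkoxy-β-hydroxy lactone (base, retro-aldol) and any tertiary allylic epoxide on the way (acid). The enabling feature is C6: a tertiary ether carbon bearing O7, the one-carbon unit C23, the hydroxylated neighbour C20 and a two-carbon stub C5–C4 that can be a vinyl group. This is the branched product pattern of a π-allyl etherification of a 2-substituted C6/C20 vinyl epoxide by the C8 hydroxyl, with the epoxide oxygen remaining as O21. In addition, C8–C14 with its Z-alkene is the C1–C6 part of nerol (1).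

## Retrosynthesis

**31 ⇒ 30 ⇒ 27 (C23–O22).** The acyl–oxygen bond is cut and C23 returned to the alcohol level, which leads through the bis-silyl ether 30 to triol 27. The lactone is made last because it is the base-sensitive part. Carrying C23 as an ester through the ring closure was rejected, since an acyl group on the allyl terminus would change the electronics of the key step. The forward reaction must oxidise the primary C23 hydroxyl of 27 in the presence of the hindered secondary C20 hydroxyl and let the tertiary O22–H capture the aldehyde. O15 and O26 must remain silylated meanwhile, hence the robust tert-butyldiphenylsilyl groups.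

**27 ⇒ 25 ⇒ 19 + 23 (C4–C3).** This cut removes the whole C1–C3/C25 arm as the stereodefined alkenyl iodide 23 and leaves a vinyl group on C6, which is what the key step delivers. Cutting C2=C3 by olefination would instead require a Z-selective synthesis of a trisubstituted alkene late in the route. Iodide 23 comes from prop-2-yn-1-ol (20) through 22 by chelation-controlled carbometalation, which fixes the geometry. The forward step needs chemoselective hydroboration of the monosubstituted alkene of 19 and a coupling with retention.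

**19 ⇒ 18 (O7–C6, key disconnection).** Cutting the ether bond at the quaternary carbon opens the ring to the acyclic hydroxy vinyl epoxide 18. The neighbouring options are worse: closing O7–C8 needs a preformed tertiary C6 alcohol as nucleophile, and any C–C closure leaves both tertiary ethers to be made separately. Precursor 18 contains only the stereocentres C8, C16 and C20, plus C6 as part of the epoxide. The forward reaction must attack the substituted allyl terminus, fix C6, and keep every other oxygen out. O22 is therefore an acetal (methoxymethyl): a silyl group there could migrate to the adjacent C8 alkoxide and unmask O22 for a six-membered closure.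

**18 ⇒ 17 ⇒ 16 ⇒ 15 ⇒ 13 (epoxide C–O bonds; C6–C5).** The epoxide is traced to the 2-vinyl allylic alcohol 15, whose free C23 hydroxyl directs a Sharpless epoxidation that sets C20 absolutely. The vinyl group is cut back to the propargylic alcohol 13, because chelation-driven carbomagnesiation installs it at C6 in one step with a single alkene geometry. That geometry (C19 trans to CH2OH) gives the epoxide epimer whose double inversion under palladium places O7 correctly. The C8 oxygen stays a 4-methoxybenzyl ether until just before the key step, because this group is removed oxidatively at neutral pH beside an acid-sensitive epoxide.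

**13 ⇒ 11 ⇒ 10 ⇒ 8 (C6–C23; C18–C19).** The hydroxymethyl carbon is removed from the alkyne terminus (acetylide plus a one-carbon electrophile), and the C18–C19 bond is cut to the 2,2-disubstituted epoxide 8 and a propargyl anion equivalent. Opening at the CH2 terminus touches neither C16 nor C8, so both centres are carried unchanged and the tertiary O22–H emerges free for acetal formation.

**8 ⇒ 7 ⇒ 6 ⇒ 5 ⇒ 3 ⇒ 2 ⇒ 1 (C16–O/C18–O; C8–C16).** Epoxy alcohol 7 is cut to the racemic isopropenyl carbinol 6, made from aldehyde 5 and an isopropenyl Grignard reagent. Aldehyde 5 is obtained from nerol (1) through 2 and 3 by cleavage of the terminal alkene. The alternative of adding a C9 nucleophile to an α-oxygenated C8 aldehyde with C16 already in place was set aside. Chelate control there leads to the C8 epimer, and the open transition state would have to distinguish a methyl from a methylene group. The hydroxyl-directed Sharpless epoxidation with kinetic resolution sets C8 and C16 together under reagent control (anti, erythro), at the price of a half-conversion ceiling.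

## Roads not taken

**Alternative 1:** The cut is O22–C16. The oxepane acid A1, with an exocyclic methylene at C16, would take up a hydrogen atom at C17 from a cobalt hydride (a Co(salen) complex, a silane and an oxidant). The tertiary C16 radical, after oxidation, would be trapped by the carboxyl to give the bridged lactone A2.
- Merits: the lactone and the C16 centre form in one step, and the tether allows only the cis-bridged product, so C16 is dictated by C6 whichever alkene isomer is used. No protecting group is needed on O22. In this respect it is better than the chosen plan, which needs an acetal on O22, a two-stage deprotection and a late oxidation.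
- Weak points: A1 already contains the oxepane and the quaternary C6 ether, which is the hard part. Hydrogen-atom transfer would also attack trisubstituted side-chain alkenes, so A2 carries truncated arms and both Z-alkenes must be built afterwards.
- Against it, the chosen plan makes C6 and the ring in one step from an open chain, takes one Z-alkene intact from nerol, and adds the other in a single stereoretentive coupling.

**Alternative 2:** The cut removes C19. The dioxabicyclo[2.2.2]octane keto lactone A3 would be expanded with Me3SiCHN2 and BF3·OEt2 to the bicyclo[3.2.2] keto lactone A4, and the C20 ketone then reduced.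
- Merits: both side chains are in place, the late stage is short, and C20 needs no protecting group. On late-stage brevity it is at least equal to the chosen plan.
- Weak points: the insertion must occur on the C18 side and stop after one carbon. The Lewis acid meets two allylic silyl ethers. The C20 ketone of A4 must be reduced to the S alcohol in a flexible seven-membered ring with no secure control element. A3 already contains both quaternary centres, so their construction is only postponed.
- Against it, the chosen plan fixes C20 by reagent control with its oxygen already attached, and creates C6 in the ring-forming step.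

**Alternative 3:** The cut is C2=C3. The methallyl ester A5, with a but-3-enyl group on C6, would undergo ring-closing metathesis (second-generation Grubbs catalyst) to the spiro eight-membered Z-lactone A6.
- Merits: the ring enforces the Z geometry, C23 is already at the acid level, and a later acyl shift from O26 to O22 would give the target lactone and the free C25 alcohol at once. On oxidation-state economy this is better than the chosen plan, and on alkene geometry it is as good.
- Weak points: an eight-membered closure to a trisubstituted alkene beside a spiro quaternary centre is slow and competes with dimerisation. A5 again presupposes the oxepane with its C6 centre.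
- Against it, the chosen plan has an equally secure Z geometry from a carbometalation-derived alkenyl iodide coupled with retention, and a key step that solves C6 rather than assuming it.

Key step: step 14

Assumption: the (S,S)-antipode of the bisphosphine is taken as matched with the (2S,3S)-epoxide of 18, by analogy with intermolecular alcohol additions to 2-substituted vinyl epoxides; the substrate-controlled double inversion points to the same C6 configuration.

## Route

Step 1
Reactants: 1 nerol
Product: 2 neryl tert-butyldiphenylsilyl ether [(2Z)-1-(tert-butyldiphenylsilyloxy)-3,7-dimethylocta-2,6-diene]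
Conditions: TBDPSCl, imidazole, DMF, 0 °C → rt
Reagents that add atoms: tert-butyl(chloro)diphenylsilane, CC(C)(C)[Si](Cl)(c1ccccc1)c1ccccc1
Why: Silylation of a primary allylic alcohol; the diphenyl(tert-butyl)silyl group is chosen because it should survive periodic acid, organolithium and Grignard reagents, titanium alkoxides, DDQ and ZnBr2/thiol, and is removed last by fluoride.

Step 2
Reactants: 2 neryl tert-butyldiphenylsilyl ether
Product: 3 racemic 6,7-epoxide of 2 [(2Z)-1-(tert-butyldiphenylsilyloxy)-6,7-epoxy-3,7-dimethyloct-2-ene]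
Conditions: mCPBA, CH2Cl2, −20 → 0 °C
Reagents that add atoms: 3-chloroperoxybenzoic acid, OOC(=O)c1cccc(Cl)c1
Why: Prilezhaev epoxidation; the terminal trialkyl alkene is the more electron-rich, while the 2,3-alkene is deactivated by the allylic C–O bond and shielded by the silyl group, so mono-epoxidation at the terminus should dominate. The new stereocentre is destroyed in step 3 and needs no control.

Step 3
Reactants: 3 racemic 6,7-epoxide of 2
Product: 5 (4Z)-6-(tert-butyldiphenylsilyloxy)-4-methylhex-4-enal, via diol 4 (not isolated)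
Conditions: H5IO6, THF/Et2O, 0 °C
Reagents that add atoms: none
Why: Periodic acid hydrolyses the trisubstituted epoxide to the glycol and cleaves it (Malaprade glycol cleavage) to the aldehyde (C8) and acetone; the Z-alkene and the silyl ether are inert to periodate.

Step 4
Reactants: 5 (4Z)-6-(tert-butyldiphenylsilyloxy)-4-methylhex-4-enal
Product: 6 racemic (6Z)-8-(tert-butyldiphenylsilyloxy)-2,6-dimethylocta-1,6-dien-3-ol
Conditions: CH2=C(CH3)MgBr, THF, −78 → 0 °C; aq. NH4Cl
Reagents that add atoms: isopropenylmagnesium bromide, CC(=C)[Mg]Br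
Why: Grignard 1,2-addition to an unhindered aldehyde forms C8–C16 and brings in C17 and C18; the carbinol is deliberately racemic because step 5 resolves it.

Step 5
Reactants: 6 racemic (6Z)-8-(tert-butyldiphenylsilyloxy)-2,6-dimethylocta-1,6-dien-3-ol
Product: 7 (1S,4Z)-6-(tert-butyldiphenylsilyloxy)-4-methyl-1-[(2R)-2-methyloxiran-2-yl]hex-4-en-1-ol
Conditions: Ti(OiPr)4 (0.15 equiv), L-(+)-DIPT (0.2 equiv), t-BuOOH (0.45 equiv), 4 Å MS, CH2Cl2, −20 °C
Reagents that add atoms: tert-butyl hydroperoxide, CC(C)(C)OO
Why: Sharpless kinetic resolution by asymmetric epoxidation: with L-(+)-tartrate the (S)-carbinol is the fast-reacting enantiomer and is epoxidised syn to the titanium-bound oxygen with the carbinol hydrogen eclipsing the 2-methyl group, which gives the erythro (anti) epoxy alcohol, so C8 (S) and C16 (R) are set together by the reagent. The (R)-enantiomer of 6 is left unreacted (at most half of 6 is converted), and the silyloxy-substituted alkene has no free allylic hydroxyl and should not react.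

Step 6
Reactants: 7 (1S,4Z)-6-(tert-butyldiphenylsilyloxy)-4-methyl-1-[(2R)-2-methyloxiran-2-yl]hex-4-en-1-ol
Product: 8 4-methoxybenzyl ether of 7 at the C8 oxygen
Conditions: NaH, PMBCl, Bu4NI (cat.), THF/DMF, 0 °C → rt
Reagents that add atoms: 4-methoxybenzyl chloride, COc1ccc(CCl)cc1
Why: Williamson etherification; Payne rearrangement would require attack of the alkoxide on the fully substituted epoxide carbon and should not compete in an aprotic medium. The benzyl-type ether cannot migrate and is later removed oxidatively at neutral pH.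

Step 7
Reactants: 8 4-methoxybenzyl ether of 7 at the C8 oxygen
Product: 10 (5R,6S,9Z)-11-(tert-butyldiphenylsilyloxy)-6-(4-methoxybenzyloxy)-5,9-dimethylundec-9-en-1-yn-5-ol, via silylalkyne 9 (not isolated)
Conditions: 1-(trimethylsilyl)propyne, n-BuLi, THF, −78 → −20 °C; then 8, DMPU, −20 °C → rt; then MeOH, K2CO3, rt
Reagents that add atoms: 1-(trimethylsilyl)propyne, CC#C[Si](C)(C)C
Why: SN2 opening of the 2,2-disubstituted epoxide at its CH2 terminus by the propargyl lithium reagent forms C18–C19 and leaves the C16–O bond and both stereocentres untouched; methanolic carbonate then cleaves the alkynyl C–Si bond in the same flask.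

Step 8
Reactants: 10 (5R,6S,9Z)-11-(tert-butyldiphenylsilyloxy)-6-(4-methoxybenzyloxy)-5,9-dimethylundec-9-en-1-yn-5-ol
Product: 11 methoxymethyl ether of 10 at the tertiary C16 oxygen
Conditions: MOMCl, i-Pr2NEt, Bu4NI (cat.), ClCH2CH2Cl, 50 °C
Reagents that add atoms: chloromethyl methyl ether, COCCl
Why: O-Alkylation of a tertiary alcohol with an α-chloro ether under amine base (acetal formation); an acetal is chosen over a silyl ether because it cannot shift to the neighbouring C8 oxygen when that oxygen becomes an alkoxide in step 14.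

Step 9
Reactants: 11 methoxymethyl ether of 10 at the tertiary C16 oxygen
Product: 13 (6R,7S,10Z)-12-(tert-butyldiphenylsilyloxy)-7-(4-methoxybenzyloxy)-6-(methoxymethoxy)-6,10-dimethyldodec-10-en-2-yn-1-ol, via lithium acetylide 12 (not isolated)
Conditions: n-BuLi, THF, −78 °C; (CH2O)n, −78 °C → rt; aq. NH4Cl
Reagents that add atoms: formaldehyde (as paraformaldehyde), C=O
Why: Deprotonation of the terminal alkyne and hydroxymethylation of the lithium acetylide introduce C23 as the propargylic alcohol needed to direct the next step.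

Step 10
Reactants: 13 (6R,7S,10Z)-12-(tert-butyldiphenylsilyloxy)-7-(4-methoxybenzyloxy)-6-(methoxymethoxy)-6,10-dimethyldodec-10-en-2-yn-1-ol
Product: 15 (2E,6R,7S,10Z)-12-(tert-butyldiphenylsilyloxy)-2-ethenyl-7-(4-methoxybenzyloxy)-6-(methoxymethoxy)-6,10-dimethyldodeca-2,10-dien-1-ol, via oxamagnesole 14 (not isolated)
Conditions: CH2=CHMgCl (5 equiv), THF/cyclohexane, reflux; aq. NH4Cl
Reagents that add atoms: vinylmagnesium chloride, C=C[Mg]Cl
Why: Chelation-driven anti-carbomagnesiation of a propargylic alcohol: the magnesium alkoxide directs the vinyl group to the proximal alkyne carbon C6 and magnesium to C20 within a five-membered oxamagnesole, so protonation gives one alkene isomer with C19 trans to the CH2OH group; this forms C6–C5.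

Step 11
Reactants: 15 (2E,6R,7S,10Z)-12-(tert-butyldiphenylsilyloxy)-2-ethenyl-7-(4-methoxybenzyloxy)-6-(methoxymethoxy)-6,10-dimethyldodeca-2,10-dien-1-ol
Product: 16 {(2S,3S)-2-ethenyl-3-[(3R,4S,7Z)-9-(tert-butyldiphenylsilyloxy)-4-(4-methoxybenzyloxy)-3-(methoxymethoxy)-3,7-dimethylnon-7-en-1-yl]oxiran-2-yl}methanol
Conditions: Ti(OiPr)4 (0.1 equiv), L-(+)-DIPT (0.14 equiv), t-BuOOH (2 equiv), 4 Å MS, CH2Cl2, −25 °C
Reagents that add atoms: tert-butyl hydroperoxide, CC(C)(C)OO
Why: Sharpless asymmetric epoxidation of an E-configured 2,3-disubstituted allylic alcohol; L-(+)-tartrate delivers oxygen to the face that makes C20 S (and C6 S), as with simple (E)-allylic alcohols, independently of the remote centres. The vinyl group is only homoallylic to the hydroxyl and the other alkene has no free allylic hydroxyl, so both should remain.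

Step 12
Reactants: 16 {(2S,3S)-2-ethenyl-3-[(3R,4S,7Z)-9-(tert-butyldiphenylsilyloxy)-4-(4-methoxybenzyloxy)-3-(methoxymethoxy)-3,7-dimethylnon-7-en-1-yl]oxiran-2-yl}methanol
Product: 17 tert-butyldimethylsilyl ether of 16 at the C23 oxygen
Conditions: TBSCl, imidazole, DMF, 0 °C → rt
Reagents that add atoms: tert-butyl(chloro)dimethylsilane, CC(C)(C)[Si](C)(C)Cl
Why: Silylation of the primary alcohol under mildly basic conditions that the epoxide tolerates; the free C23 hydroxyl must be masked so that it cannot attack the π-allyl complex in step 14.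

Step 13
Reactants: 17 tert-butyldimethylsilyl ether of 16 at the C23 oxygen
Product: 18 (3Z,6S,7R)-9-[(2S,3S)-3-(tert-butyldimethylsilyloxymethyl)-3-ethenyloxiran-2-yl]-1-(tert-butyldiphenylsilyloxy)-7-(methoxymethoxy)-3,7-dimethylnon-3-en-6-ol
Conditions: DDQ, CH2Cl2/pH 7 phosphate buffer (10:1), 0 °C
Reagents that add atoms: none
Why: Oxidative cleavage of the 4-methoxybenzyl ether by DDQ (hydride abstraction from the electron-rich benzylic position, hydrolysis of the oxocarbenium ion); the buffer should protect the tertiary allylic epoxide from acid, and silyl ethers, acetal and alkenes are inert.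

Step 14
Reactants: 18 (3Z,6S,7R)-9-[(2S,3S)-3-(tert-butyldimethylsilyloxymethyl)-3-ethenyloxiran-2-yl]-1-(tert-butyldiphenylsilyloxy)-7-(methoxymethoxy)-3,7-dimethylnon-3-en-6-ol
Product: 19 (2S,3S,6R,7S)-2-(tert-butyldimethylsilyloxymethyl)-7-[(3Z)-5-(tert-butyldiphenylsilyloxy)-3-methylpent-3-en-1-yl]-2-ethenyl-6-(methoxymethoxy)-6-methyloxepan-3-ol
Conditions: Pd2(dba)3·CHCl3 (2.5 mol %), (1S,2S)-N,N′-bis[2-(diphenylphosphino)benzoyl]cyclohexane-1,2-diamine (7.5 mol %), BEt3 (20 mol %), CH2Cl2 (0.02 M), rt
Reagents that add atoms: none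
Why: Zerovalent palladium ionises the vinyl epoxide with inversion at C6 to a zwitterionic π-allyl complex (C4–C5–C6) carrying the C20 alkoxide. BEt3 binds this alkoxide and, after proton transfer, the C8 oxygen, so that a cyclic borate delivers O7 to the substituted terminus C6 on the face opposite to palladium (second inversion). The closest known reaction type is the palladium/trialkylborane-catalysed dynamic kinetic asymmetric addition of alcohols to 2-substituted vinyl epoxides (Tsuji–Trost etherification), together with palladium-catalysed cyclisations of hydroxy vinyl epoxides to five- and six-membered ethers; only the ring size is extended here. The oxepane closes in a 7-exo mode, with C5=C4 left exocyclic as the vinyl group; attack at C4 would give a nine-membered ring and should not compete. The new stereocentre C6 is controlled twice: double inversion of the (2S,3S)-epoxide puts O7 where the epoxide oxygen was, and the chiral ligand selects the same π-allyl diastereomer if the complex equilibrates by π–σ–π through C4. C20 keeps its C–O bond and configuration and appears as the free hydroxyl. The step needs branched regioselectivity and capture faster than hydride shift or β-hydride elimination; the borate tether provides the first, and the acetal on O22 and the silyl ether on O23 ensure that no other oxygen can compete.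

Step 15
Reactants: 20 prop-2-yn-1-ol
Product: 22 (2Z)-3-iodo-2-methylprop-2-en-1-ol, via oxamagnesole 21 (not isolated)
Conditions: MeMgBr (2.5 equiv), CuI (10 mol %), THF, −10 °C → rt; then I2, −78 → 0 °C
Reagents that add atoms: methylmagnesium bromide, C[Mg]Br; iodine, II
Why: Copper-catalysed chelation-controlled carbomagnesiation of propargyl alcohol places methyl on C2 and magnesium on C3 cis to the CH2O group; iodinolysis with retention should give only the Z-iodoalkene.

Step 16
Reactants: 22 (2Z)-3-iodo-2-methylprop-2-en-1-ol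
Product: 23 (2Z)-1-(tert-butyldiphenylsilyloxy)-3-iodo-2-methylprop-2-ene
Conditions: TBDPSCl, imidazole, DMF, rt
Reagents that add atoms: tert-butyl(chloro)diphenylsilane, CC(C)(C)[Si](Cl)(c1ccccc1)c1ccccc1
Why: Silylation of the primary allylic alcohol with the same robust group as on O15, so that both are removed together in step 20.

Step 17
Reactants: 19 (2S,3S,6R,7S)-2-(tert-butyldimethylsilyloxymethyl)-7-[(3Z)-5-(tert-butyldiphenylsilyloxy)-3-methylpent-3-en-1-yl]-2-ethenyl-6-(methoxymethoxy)-6-methyloxepan-3-ol; 23 (2Z)-1-(tert-butyldiphenylsilyloxy)-3-iodo-2-methylprop-2-ene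
Product: 25 (2S,3S,6R,7S)-2-(tert-butyldimethylsilyloxymethyl)-2-[(3Z)-5-(tert-butyldiphenylsilyloxy)-4-methylpent-3-en-1-yl]-7-[(3Z)-5-(tert-butyldiphenylsilyloxy)-3-methylpent-3-en-1-yl]-6-(methoxymethoxy)-6-methyloxepan-3-ol, via alkylborane 24 (not isolated)
Conditions: 9-BBN (2.5 equiv), THF, rt → 40 °C; then 23, PdCl2(dppf) (5 mol %), AsPh3, Cs2CO3, DMF/H2O, rt
Reagents that add atoms: none
Why: 9-BBN adds to the monosubstituted alkene far faster than to the trisubstituted one and places boron on terminal C4; B-alkyl Suzuki–Miyaura coupling with the alkenyl iodide then forms C4–C3 with retention of the Z geometry. The excess of borane allows for reversible borinate formation at the free C20 hydroxyl.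

Step 18
Reactants: 25 (2S,3S,6R,7S)-2-(tert-butyldimethylsilyloxymethyl)-2-[(3Z)-5-(tert-butyldiphenylsilyloxy)-4-methylpent-3-en-1-yl]-7-[(3Z)-5-(tert-butyldiphenylsilyloxy)-3-methylpent-3-en-1-yl]-6-(methoxymethoxy)-6-methyloxepan-3-ol
Product: 27 (2S,3S,6R,7S)-2-(hydroxymethyl)-2-[(3Z)-5-(tert-butyldiphenylsilyloxy)-4-methylpent-3-en-1-yl]-7-[(3Z)-5-(tert-butyldiphenylsilyloxy)-3-methylpent-3-en-1-yl]-6-methyloxepane-3,6-diol, via silyl ether 26 (not isolated)
Conditions: ZnBr2, n-PrSH, CH2Cl2, 0 °C; then MeOH, CSA (cat.), 0 °C → rt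
Reagents that add atoms: none
Why: Lewis acid/thiol cleavage of the methoxymethyl acetal (the thiol captures the methoxymethyl cation; O22 has no neighbouring free hydroxyl that could form a cyclic formal), then acid methanolysis of the primary tert-butyldimethylsilyl ether. Primary tert-butyldiphenylsilyl ethers are far more acid-stable and should remain.

Step 19
Reactants: 27 (2S,3S,6R,7S)-2-(hydroxymethyl)-2-[(3Z)-5-(tert-butyldiphenylsilyloxy)-4-methylpent-3-en-1-yl]-7-[(3Z)-5-(tert-butyldiphenylsilyloxy)-3-methylpent-3-en-1-yl]-6-methyloxepane-3,6-diol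
Product: 30 bis(tert-butyldiphenylsilyl) ether of 31 at O15 and O26, via aldehyde 28 (not isolated), via lactol 29 (not isolated)
Conditions: TEMPO (0.2 equiv), PhI(OAc)2 (2.5 equiv), CH2Cl2, rt
Reagents that add atoms: none
Why: Oxoammonium oxidation (TEMPO/PhI(OAc)2 oxidative lactonisation) is selective for the primary C23 alcohol over the hindered secondary C20 alcohol; the aldehyde is captured by the tertiary O22–H as the bridged lactol, which is oxidised on to the lactone. Only the cis arrangement of C23 and O22 set in steps 5 and 14 allows the bridge.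

Step 20
Reactants: 30 bis(tert-butyldiphenylsilyl) ether of 31 at O15 and O26
Product: 31 (1R,2S,5R,9S)-2-hydroxy-1-[(3Z)-5-hydroxy-4-methylpent-3-en-1-yl]-9-[(3Z)-5-hydroxy-3-methylpent-3-en-1-yl]-5-methyl-6,8-dioxabicyclo[3.2.2]nonan-7-one
Conditions: Bu4NF, AcOH, THF, 0 °C → rt
Reagents that add atoms: none
Why: Fluoride desilylation of the two primary allylic silyl ethers; buffering with acetic acid should keep the α-alkoxy-β-hydroxy lactone from base-induced opening or retro-aldol cleavage.

## Compound list

1 | nerol, (2Z)-3,7-dimethylocta-2,6-dien-1-ol | CC(C)=CCC/C(C)=C\CO | starting material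
2 | neryl tert-butyldiphenylsilyl ether | CC(C)=CCC/C(C)=C\CO[Si](c1ccccc1)(c1ccccc1)C(C)(C)C | intermediate
3 | racemic (2Z)-1-(tert-butyldiphenylsilyloxy)-6,7-epoxy-3,7-dimethyloct-2-ene | CC1(C)OC1CC/C(C)=C\CO[Si](c1ccccc1)(c1ccccc1)C(C)(C)C | intermediate
4 | racemic (6Z)-8-(tert-butyldiphenylsilyloxy)-2,6-dimethyloct-6-ene-2,3-diol (not isolated) | CC(C)(O)C(O)CC/C(C)=C\CO[Si](c1ccccc1)(c1ccccc1)C(C)(C)C | intermediate
5 | (4Z)-6-(tert-butyldiphenylsilyloxy)-4-methylhex-4-enal | O=CCC/C(C)=C\CO[Si](c1ccccc1)(c1ccccc1)C(C)(C)C | intermediate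
6 | racemic (6Z)-8-(tert-butyldiphenylsilyloxy)-2,6-dimethylocta-1,6-dien-3-ol | C=C(C)C(O)CC/C(C)=C\CO[Si](c1ccccc1)(c1ccccc1)C(C)(C)C | intermediate
7 | (1S,4Z)-6-(tert-butyldiphenylsilyloxy)-4-methyl-1-[(2R)-2-methyloxiran-2-yl]hex-4-en-1-ol | C[C@]1(OC1)[C@@H](O)CC/C(C)=C\CO[Si](c1ccccc1)(c1ccccc1)C(C)(C)C | intermediate
8 | 4-methoxybenzyl ether of 7 (C8 oxygen) | C[C@]1(OC1)[C@@H](OCc1ccc(OC)cc1)CC/C(C)=C\CO[Si](c1ccccc1)(c1ccccc1)C(C)(C)C | intermediate
9 | (5R,6S,9Z)-11-(tert-butyldiphenylsilyloxy)-6-(4-methoxybenzyloxy)-5,9-dimethyl-1-(trimethylsilyl)undec-9-en-1-yn-5-ol (not isolated) | C[C@@](O)(CCC#C[Si](C)(C)C)[C@@H](OCc1ccc(OC)cc1)CC/C(C)=C\CO[Si](c1ccccc1)(c1ccccc1)C(C)(C)C | intermediate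
10 | (5R,6S,9Z)-11-(tert-butyldiphenylsilyloxy)-6-(4-methoxybenzyloxy)-5,9-dimethylundec-9-en-1-yn-5-ol | C[C@@](O)(CCC#C)[C@@H](OCc1ccc(OC)cc1)CC/C(C)=C\CO[Si](c1ccccc1)(c1ccccc1)C(C)(C)C | intermediate
11 | methoxymethyl ether of 10 (tertiary C16 oxygen) | C[C@@](OCOC)(CCC#C)[C@@H](OCc1ccc(OC)cc1)CC/C(C)=C\CO[Si](c1ccccc1)(c1ccccc1)C(C)(C)C | intermediate
12 | lithium acetylide of 11 (not isolated) | C[C@@](OCOC)(CCC#C[Li])[C@@H](OCc1ccc(OC)cc1)CC/C(C)=C\CO[Si](c1ccccc1)(c1ccccc1)C(C)(C)C | intermediate
13 | (6R,7S,10Z)-12-(tert-butyldiphenylsilyloxy)-7-(4-methoxybenzyloxy)-6-(methoxymethoxy)-6,10-dimethyldodec-10-en-2-yn-1-ol | C[C@@](OCOC)(CCC#CCO)[C@@H](OCc1ccc(OC)cc1)CC/C(C)=C\CO[Si](c1ccccc1)(c1ccccc1)C(C)(C)C | intermediate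
14 | 4-ethenyl-2,5-dihydro-1,2-oxamagnesole from 13, magnesium on C20 and the C23 oxygen (not isolated) | C[C@@](OCOC)(CCC1=C(C=C)CO[Mg]1)[C@@H](OCc1ccc(OC)cc1)CC/C(C)=C\CO[Si](c1ccccc1)(c1ccccc1)C(C)(C)C | intermediate
15 | (2E,6R,7S,10Z)-12-(tert-butyldiphenylsilyloxy)-2-ethenyl-7-(4-methoxybenzyloxy)-6-(methoxymethoxy)-6,10-dimethyldodeca-2,10-dien-1-ol | C[C@@](OCOC)(CC/C=C(\C=C)CO)[C@@H](OCc1ccc(OC)cc1)CC/C(C)=C\CO[Si](c1ccccc1)(c1ccccc1)C(C)(C)C | intermediate
16 | {(2S,3S)-2-ethenyl-3-[(3R,4S,7Z)-9-(tert-butyldiphenylsilyloxy)-4-(4-methoxybenzyloxy)-3-(methoxymethoxy)-3,7-dimethylnon-7-en-1-yl]oxiran-2-yl}methanol | C[C@@](OCOC)(CC[C@@H]1O[C@@]1(C=C)CO)[C@@H](OCc1ccc(OC)cc1)CC/C(C)=C\CO[Si](c1ccccc1)(c1ccccc1)C(C)(C)C | intermediate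
17 | tert-butyldimethylsilyl ether of 16 (C23 oxygen) | C[C@@](OCOC)(CC[C@@H]1O[C@@]1(C=C)CO[Si](C)(C)C(C)(C)C)[C@@H](OCc1ccc(OC)cc1)CC/C(C)=C\CO[Si](c1ccccc1)(c1ccccc1)C(C)(C)C | intermediate
18 | (3Z,6S,7R)-9-[(2S,3S)-3-(tert-butyldimethylsilyloxymethyl)-3-ethenyloxiran-2-yl]-1-(tert-butyldiphenylsilyloxy)-7-(methoxymethoxy)-3,7-dimethylnon-3-en-6-ol | C=C[C@@]1(CO[Si](C)(C)C(C)(C)C)O[C@H]1CC[C@@](C)(OCOC)[C@@H](O)CC/C(C)=C\CO[Si](c2ccccc2)(c2ccccc2)C(C)(C)C | intermediate
19 | (2S,3S,6R,7S)-2-(tert-butyldimethylsilyloxymethyl)-7-[(3Z)-5-(tert-butyldiphenylsilyloxy)-3-methylpent-3-en-1-yl]-2-ethenyl-6-(methoxymethoxy)-6-methyloxepan-3-ol | C=C[C@@]1(CO[Si](C)(C)C(C)(C)C)O[C@@H](CC/C(C)=C\CO[Si](c2ccccc2)(c2ccccc2)C(C)(C)C)[C@](C)(OCOC)CC[C@@H]1O | intermediate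
20 | prop-2-yn-1-ol | C#CCO | starting material
21 | 4-methyl-2,5-dihydro-1,2-oxamagnesole from 20 (not isolated) | CC1=C[Mg]OC1 | intermediate
22 | (2Z)-3-iodo-2-methylprop-2-en-1-ol | C/C(=C/I)CO | intermediate
23 | (2Z)-1-(tert-butyldiphenylsilyloxy)-3-iodo-2-methylprop-2-ene | C/C(=C/I)CO[Si](c1ccccc1)(c1ccccc1)C(C)(C)C | intermediate
24 | B-alkyl-9-borabicyclo[3.3.1]nonane from 19, boron on C4 (not isolated) | C1CCC2CCCC1B2CC[C@@]1(CO[Si](C)(C)C(C)(C)C)O[C@@H](CC/C(C)=C\CO[Si](c2ccccc2)(c2ccccc2)C(C)(C)C)[C@](C)(OCOC)CC[C@@H]1O | intermediate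
25 | (2S,3S,6R,7S)-2-(tert-butyldimethylsilyloxymethyl)-2-[(3Z)-5-(tert-butyldiphenylsilyloxy)-4-methylpent-3-en-1-yl]-7-[(3Z)-5-(tert-butyldiphenylsilyloxy)-3-methylpent-3-en-1-yl]-6-(methoxymethoxy)-6-methyloxepan-3-ol | C/C(=C/CC[C@@]1(CO[Si](C)(C)C(C)(C)C)O[C@@H](CC/C(C)=C\CO[Si](c2ccccc2)(c2ccccc2)C(C)(C)C)[C@](C)(OCOC)CC[C@@H]1O)CO[Si](c1ccccc1)(c1ccccc1)C(C)(C)C | intermediate
26 | 25 without the methoxymethyl group: free tertiary O22–H, C23 oxygen still silylated (not isolated) | C/C(=C/CC[C@@]1(CO[Si](C)(C)C(C)(C)C)O[C@@H](CC/C(C)=C\CO[Si](c2ccccc2)(c2ccccc2)C(C)(C)C)[C@](C)(O)CC[C@@H]1O)CO[Si](c1ccccc1)(c1ccccc1)C(C)(C)C | intermediate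
27 | (2S,3S,6R,7S)-2-(hydroxymethyl)-2-[(3Z)-5-(tert-butyldiphenylsilyloxy)-4-methylpent-3-en-1-yl]-7-[(3Z)-5-(tert-butyldiphenylsilyloxy)-3-methylpent-3-en-1-yl]-6-methyloxepane-3,6-diol | C/C(=C/CC[C@@]1(CO)O[C@@H](CC/C(C)=C\CO[Si](c2ccccc2)(c2ccccc2)C(C)(C)C)[C@](C)(O)CC[C@@H]1O)CO[Si](c1ccccc1)(c1ccccc1)C(C)(C)C | intermediate
28 | C23 aldehyde of 27 (not isolated) | C/C(=C/CC[C@@]1(C=O)O[C@@H](CC/C(C)=C\CO[Si](c2ccccc2)(c2ccccc2)C(C)(C)C)[C@](C)(O)CC[C@@H]1O)CO[Si](c1ccccc1)(c1ccccc1)C(C)(C)C | intermediate
29 | bridged lactol, 7-hydroxy-6,8-dioxabicyclo[3.2.2]nonane, epimers at C23 (not isolated) | C/C(=C/CC[C@@]12O[C@@H](CC/C(C)=C\CO[Si](c3ccccc3)(c3ccccc3)C(C)(C)C)[C@@](C)(CC[C@@H]1O)OC2O)CO[Si](c1ccccc1)(c1ccccc1)C(C)(C)C | intermediate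
30 | bis(tert-butyldiphenylsilyl) ether of 31 at O15 and O26 | C/C(=C/CC[C@@]12O[C@@H](CC/C(C)=C\CO[Si](c3ccccc3)(c3ccccc3)C(C)(C)C)[C@@](C)(CC[C@@H]1O)OC2=O)CO[Si](c1ccccc1)(c1ccccc1)C(C)(C)C | intermediate
31 | (1R,2S,5R,9S)-2-hydroxy-1-[(3Z)-5-hydroxy-4-methylpent-3-en-1-yl]-9-[(3Z)-5-hydroxy-3-methylpent-3-en-1-yl]-5-methyl-6,8-dioxabicyclo[3.2.2]nonan-7-one | C/C(=C/CC[C@@]12O[C@@H](CC/C(C)=C\CO)[C@@](C)(CC[C@@H]1O)OC2=O)CO | target

## Step count and least certain steps

Total step count: 20. Longest linear sequence: 18 steps (steps 1–14 and 17–20, from nerol 1); steps 15 and 16 make the coupling partner 23.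

**Step 14 (key step).** The seven-membered closure may be slower than collapse of the zwitterionic π-allyl complex by hydride shift or β-hydride elimination, and a mismatched ligand could erode the C6 selectivity through partial equilibration. Switching the ligand antipode or using an achiral bisphosphine is the first remedy. The fallback with a different approach is an acid-promoted, vinyl-activated endo cyclisation of the C6-epimeric hydroxy vinyl epoxide, which is SN2-like with inversion at C6. It sets out from 13 and returns at 19.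
- Palladium-catalysed syn-hydrostannation of 13 (PdCl2(PPh3)2, Bu3SnH) should give the (2E)-2-(tributylstannyl) allylic alcohol F1, with tin on C6 and C19 cis to the CH2OH group; the regioisomer is separated.
- Stille coupling with vinyl bromide (Pd(PPh3)4, CuI, CsF, DMF) gives the (2Z)-2-ethenyl dienol F2.
- Sharpless epoxidation with D-(−)-DIPT gives the (2R,3S)-epoxy alcohol F3, in which C20 is again S and C6 is opposite to that in 16.
- Silylation (TBSCl, imidazole) gives the silyl ether F4, and DDQ in buffered CH2Cl2 gives the hydroxy vinyl epoxide F5, the C6 epimer of 18.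
- CSA (cat.) in CH2Cl2 at −20 °C lets the C8 hydroxyl open the tertiary allylic epoxide carbon with inversion (7-endo) to give 19.

**Step 5.** Rate discrimination between the enantiomers of 6 may be incomplete, which would lower the enantiomeric purity of 7 at useful conversion, and half of the material is lost in any case. The fallback replaces resolution by enantioselective reduction; it sets out from 6 and returns at 7.
- Dess–Martin oxidation gives the isopropenyl ketone F6.
- Corey–Bakshi–Shibata reduction ((R)-Me-CBS oxazaborolidine, catecholborane, toluene, −78 °C) gives the (S)-alcohol F7.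
- Matched Sharpless epoxidation (L-(+)-DIPT, a full equivalent of oxidant) gives 7.

**Step 10.** Carbomagnesiation of the hindered internal alkyne may be sluggish, and at reflux the magnesium Lewis acid may cleave the methoxymethyl acetal (chelation through the neighbouring C8 oxygen). The fallback separates hydrometalation from C–C bond formation; it sets out from 13 and returns at 15.
- Hydroxyl-directed trans-hydrostannation ([Cp*RuCl]4, Bu3SnH, CH2Cl2, rt) gives the (2Z)-2-(tributylstannyl) allylic alcohol F8, with tin on C6 cis to C19.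
- Stille coupling with vinyl bromide (Pd(PPh3)4, CuI, CsF, DMF) gives 15.

**Step 11.** The titanium alkoxide may open the product at its tertiary allylic epoxide carbon, or turnover may be slow with the 2-vinyl substituent. The fallback uses an epoxidation without a Lewis acid or a free hydroxyl; it sets out from 15 and returns at 17.
- Silylation of 15 (TBSCl, imidazole) gives the dienyl silyl ether F9.
- Jacobsen–Katsuki epoxidation gives 17. The antipode of [N,N′-bis(3,5-di-tert-butylsalicylidene)cyclohexane-1,2-diaminato]manganese chloride, (salen)MnCl, is chosen to deliver the (2S,3S)-epoxide (NaOCl, 4-phenylpyridine N-oxide, CH2Cl2, 0 °C); the conjugated trisubstituted alkene should react in preference to the isolated one.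

**Step 19.** Formation of the bridged lactol from aldehyde 28 may be unfavourable (the dioxanone ring is held in a boat), so oxidation could stall at the aldehyde or move on to the C20 hydroxyl. The fallback separates oxidation from ring closure; it sets out from 27 and returns at 30.
- TEMPO (cat.), NaOCl (cat.) and NaClO2 in MeCN/phosphate buffer oxidise only the primary alcohol, giving the hydroxy acid F10.
- Yamaguchi lactonisation (2,4,6-trichlorobenzoyl chloride, Et3N; then DMAP, toluene) closes the lactone onto the tertiary O22–H to give 30.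

## Further compounds

F1 | step 14 | (2E,6R,7S,10Z)-12-(tert-butyldiphenylsilyloxy)-7-(4-methoxybenzyloxy)-6-(methoxymethoxy)-6,10-dimethyl-2-(tributylstannyl)dodeca-2,10-dien-1-ol | C[C@@](OCOC)(CC/C=C(/[Sn](CCCC)(CCCC)CCCC)CO)[C@@H](OCc1ccc(OC)cc1)CC/C(C)=C\CO[Si](c1ccccc1)(c1ccccc1)C(C)(C)C
F2 | step 14 | (2Z,6R,7S,10Z)-12-(tert-butyldiphenylsilyloxy)-2-ethenyl-7-(4-methoxybenzyloxy)-6-(methoxymethoxy)-6,10-dimethyldodeca-2,10-dien-1-ol | C[C@@](OCOC)(CC/C=C(/C=C)CO)[C@@H](OCc1ccc(OC)cc1)CC/C(C)=C\CO[Si](c1ccccc1)(c1ccccc1)C(C)(C)C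
F3 | step 14 | {(2R,3S)-2-ethenyl-3-[(3R,4S,7Z)-9-(tert-butyldiphenylsilyloxy)-4-(4-methoxybenzyloxy)-3-(methoxymethoxy)-3,7-dimethylnon-7-en-1-yl]oxiran-2-yl}methanol | C[C@@](OCOC)(CC[C@@H]1O[C@]1(C=C)CO)[C@@H](OCc1ccc(OC)cc1)CC/C(C)=C\CO[Si](c1ccccc1)(c1ccccc1)C(C)(C)C
F4 | step 14 | tert-butyldimethylsilyl ether of F3 (C23 oxygen) | C[C@@](OCOC)(CC[C@@H]1O[C@]1(C=C)CO[Si](C)(C)C(C)(C)C)[C@@H](OCc1ccc(OC)cc1)CC/C(C)=C\CO[Si](c1ccccc1)(c1ccccc1)C(C)(C)C
F5 | step 14 | (3Z,6S,7R)-9-[(2S,3R)-3-(tert-butyldimethylsilyloxymethyl)-3-ethenyloxiran-2-yl]-1-(tert-butyldiphenylsilyloxy)-7-(methoxymethoxy)-3,7-dimethylnon-3-en-6-ol (C6 epimer of 18) | C=C[C@]1(CO[Si](C)(C)C(C)(C)C)O[C@H]1CC[C@@](C)(OCOC)[C@@H](O)CC/C(C)=C\CO[Si](c2ccccc2)(c2ccccc2)C(C)(C)C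
F6 | step 5 | (6Z)-8-(tert-butyldiphenylsilyloxy)-2,6-dimethylocta-1,6-dien-3-one | C=C(C)C(=O)CC/C(C)=C\CO[Si](c1ccccc1)(c1ccccc1)C(C)(C)C
F7 | step 5 | (3S,6Z)-8-(tert-butyldiphenylsilyloxy)-2,6-dimethylocta-1,6-dien-3-ol | C=C(C)[C@@H](O)CC/C(C)=C\CO[Si](c1ccccc1)(c1ccccc1)C(C)(C)C
F8 | step 10 | (2Z,6R,7S,10Z)-12-(tert-butyldiphenylsilyloxy)-7-(4-methoxybenzyloxy)-6-(methoxymethoxy)-6,10-dimethyl-2-(tributylstannyl)dodeca-2,10-dien-1-ol | C[C@@](OCOC)(CC/C=C(\[Sn](CCCC)(CCCC)CCCC)CO)[C@@H](OCc1ccc(OC)cc1)CC/C(C)=C\CO[Si](c1ccccc1)(c1ccccc1)C(C)(C)C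
F9 | step 11 | tert-butyldimethylsilyl ether of 15 (C23 oxygen) | C[C@@](OCOC)(CC/C=C(\C=C)CO[Si](C)(C)C(C)(C)C)[C@@H](OCc1ccc(OC)cc1)CC/C(C)=C\CO[Si](c1ccccc1)(c1ccccc1)C(C)(C)C
F10 | step 19 | (2R,3S,6R,7S)-2-[(3Z)-5-(tert-butyldiphenylsilyloxy)-4-methylpent-3-en-1-yl]-7-[(3Z)-5-(tert-butyldiphenylsilyloxy)-3-methylpent-3-en-1-yl]-3,6-dihydroxy-6-methyloxepane-2-carboxylic acid | C/C(=C/CC[C@@]1(C(=O)O)O[C@@H](CC/C(C)=C\CO[Si](c2ccccc2)(c2ccccc2)C(C)(C)C)[C@](C)(O)CC[C@@H]1O)CO[Si](c1ccccc1)(c1ccccc1)C(C)(C)C
A1 | alternative 1 | 6-methylene oxepane-2-carboxylic acid with 2-(2-benzyloxyethyl), 3-(tert-butyldimethylsilyloxy) and 7-[2-(tert-butyldiphenylsilyloxy)ethyl] groups | C(OCc1ccccc1)C[C@@]2(C(=O)O)O[C@@H](CCO[Si](c4ccccc4)(c4ccccc4)C(C)(C)C)C(=C)CC[C@@H]2O[Si](C)(C)C(C)(C)C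
A2 | alternative 1 | bridged lactone core (6,8-dioxabicyclo[3.2.2]nonan-7-one) with protected hydroxyethyl arms on C6 and C8 | C(OCc1ccccc1)C[C@@]23O[C@@H](CCO[Si](c4ccccc4)(c4ccccc4)C(C)(C)C)[C@@](C)(CC[C@@H]2O[Si](C)(C)C(C)(C)C)OC3=O
A3 | alternative 2 | dioxabicyclo[2.2.2]octane keto lactone, C20 ketone bonded directly to C18, both arms as tert-butyldimethylsilyl ethers | C/C(=C/CC[C@@]12O[C@@H](CC/C(C)=C\CO[Si](C)(C)C(C)(C)C)[C@@](C)(CC1=O)OC2=O)CO[Si](C)(C)C(C)(C)C
A4 | alternative 2 | bicyclo[3.2.2] keto lactone with the ketone at C20 | C/C(=C/CC[C@@]12O[C@@H](CC/C(C)=C\CO[Si](C)(C)C(C)(C)C)[C@@](C)(CCC1=O)OC2=O)CO[Si](C)(C)C(C)(C)C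
A5 | alternative 3 | methallyl ester of the 6-(but-3-enyl)oxepane C23 acid, O22 triethylsilyl, O21 and O15 tert-butyldimethylsilyl | C=CCC[C@@]1(C(=O)OCC(C)=C)O[C@@H](CC/C(C)=C\CO[Si](C)(C)C(C)(C)C)[C@](C)(O[Si](CC)(CC)CC)CC[C@@H]1O[Si](C)(C)C(C)(C)C
A6 | alternative 3 | oxepane spiro-fused at C6 to the eight-membered Z-lactone | C/C1=C/CC[C@@]2(C(=O)OC1)O[C@@H](CC/C(C)=C\CO[Si](C)(C)C(C)(C)C)[C@](C)(O[Si](CC)(CC)CC)CC[C@@H]2O[Si](C)(C)C(C)(C)C
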